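**Plan**
- Retrosynthesis cuts, in order: the C=C bond of the C5 propenol chain (back to a 5‑formyl group), the O1–C7a bond of ring B (the dihydrofuran), the C2–O and C3–H bonds (back to an (E)-alkene), and the C3–C3a aryl–alkenyl bond. This leaves a ring A fluoroarene and a ring C propenylboronate.
- Forward: ring A (4‑fluoro‑3‑methoxybenzaldehyde, masked as its acetal) is iodinated next to fluorine and coupled with the ring C (Z)-alkenylboronate. The (E)-alkene is hydroborated, the formyl group is unmasked, ring B closes through O1–C7a, and the chain is finished by olefination and reduction.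
- Enabling feature: C7a of ring A is para to C5, and the C5 propenol chain is grown from a formyl group, so a C7a–F bond is activated for displacement by the alkoxide on C2.
- Stereochemistry: the alkene geometry comes from syn borylcupration and a stereoretentive coupling. Syn H–B addition to the (E)-alkene gives the like (threo) alcohol, which becomes the trans C2/C3 ring. The absolute sense comes from monoisopinocampheylborane. The ring closure breaks no bond at either centre.

Key step: step 8

Assumption: monoisopinocampheylborane is taken to attack alkene 9 with the facial sense it shows towards 1‑phenylcyclopentene, which calls for the reagent made from (−)-α-pinene; if the sense proves opposite, the reagent from (+)-α-pinene is used in the same way.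

**Step 1**
Reactants: 1 4-fluoro-3-methoxybenzaldehyde
Product: 2 4-(dimethoxymethyl)-1-fluoro-2-methoxybenzene
Conditions: HC(OMe)3, MeOH, TsOH·H2O (cat.), rt; Et3N quench
Reagents that add atoms: trimethyl orthoformate, COC(OC)OC; methanol, CO
Why: Acid-catalysed acetalisation with the orthoformate as water scavenger masks the formyl group against the organolithium, borane and basic steps that follow, and a dimethyl acetal can later be removed under very mild acid.

**Step 2**
Reactants: 2 4-(dimethoxymethyl)-1-fluoro-2-methoxybenzene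
Product: 4 5-(dimethoxymethyl)-2-fluoro-1-iodo-3-methoxybenzene, via aryllithium 3 (not isolated)
Conditions: n-BuLi, PMDTA, THF, −78 °C; then I2, −78 °C → rt
Reagents that add atoms: iodine, II
Why: Directed ortho-metalation with amine-saturated butyllithium is acidity-controlled and should remove the unhindered proton next to fluorine rather than the proton flanked by methoxy and acetal; iodination at −78 °C traps the aryllithium before LiF loss can occur.

**Step 3**
Reactants: 5 4-iodo-1,2-dimethoxybenzene; 6 propyne
Product: 7 1,2-dimethoxy-4-(prop-1-yn-1-yl)benzene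
Conditions: PdCl2(PPh3)2 (cat.), CuI (cat.), Et3N, THF, rt, sealed vessel
Reagents that add atoms: none
Why: Sonogashira coupling of an aryl iodide with a terminal alkyne is reliable at room temperature and tolerates the electron-rich ring.

**Step 4**
Reactants: 7 1,2-dimethoxy-4-(prop-1-yn-1-yl)benzene
Product: 8 2-[(Z)-1-(3,4-dimethoxyphenyl)prop-1-en-2-yl]-4,4,5,5-tetramethyl-1,3,2-dioxaborolane
Conditions: B2pin2, CuCl (cat.), NaOt-Bu (cat.), P(p-tol)3 (cat.), MeOH, THF, rt
Reagents that add atoms: bis(pinacolato)diboron, CC1(C)OB(OC1(C)C)B1OC(C)(C)C(C)(C)O1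
Why: Copper-catalysed formal hydroboration (syn borylcupration, then protonation by methanol with retention) puts copper on the aryl-bearing carbon and boron on the methyl-bearing carbon, so the aryl group ends up trans to boron.

**Step 5**
Reactants: 4 5-(dimethoxymethyl)-2-fluoro-1-iodo-3-methoxybenzene; 8 2-[(Z)-1-(3,4-dimethoxyphenyl)prop-1-en-2-yl]-4,4,5,5-tetramethyl-1,3,2-dioxaborolane
Product: 9 5-(dimethoxymethyl)-1-[(E)-1-(3,4-dimethoxyphenyl)prop-1-en-2-yl]-2-fluoro-3-methoxybenzene
Conditions: Pd(dppf)Cl2 (cat.), K3PO4, 1,4-dioxane/H2O, 80 °C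
Reagents that add atoms: none
Why: Suzuki–Miyaura coupling replaces boron by the ring A aryl group with retention of alkene geometry, giving the (E)-alkene with the two aryl groups trans; the C–F bond and the acetal are inert to the basic aqueous conditions.

**Step 6**
Reactants: 9 5-(dimethoxymethyl)-1-[(E)-1-(3,4-dimethoxyphenyl)prop-1-en-2-yl]-2-fluoro-3-methoxybenzene
Product: 11 (1S,2S)-2-[5-(dimethoxymethyl)-2-fluoro-3-methoxyphenyl]-1-(3,4-dimethoxyphenyl)propan-1-ol, via alkyl(isopinocampheyl)borane 10 (not isolated)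
Conditions: IpcBH2 [from (−)-α-pinene], THF, −25 → 0 °C; then NaOH, H2O2, H2O, 0 °C → rt
Reagents that add atoms: hydrogen peroxide, OO
Why: Brown asymmetric hydroboration–oxidation places boron on the less substituted benzylic CH carbon and hydrogen on the methyl-bearing carbon from the same face, so the (E)-geometry gives the like (1S,2S) relationship; the isopinocampheyl group selects the alkene face, and peroxide oxidation replaces boron by oxygen with retention.

**Step 7**
Reactants: 11 (1S,2S)-2-[5-(dimethoxymethyl)-2-fluoro-3-methoxyphenyl]-1-(3,4-dimethoxyphenyl)propan-1-ol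
Product: 12 3-[(1S,2S)-1-(3,4-dimethoxyphenyl)-1-hydroxypropan-2-yl]-4-fluoro-5-methoxybenzaldehyde
Conditions: PPTS (cat.), acetone/H2O, rt
Reagents that add atoms: water, O
Why: Acid-catalysed hydrolysis of a dimethyl acetal runs under acid weak enough to leave the electron-rich benzylic alcohol un-ionised, so neither stereocentre is disturbed.

**Step 8**
Reactants: 12 3-[(1S,2S)-1-(3,4-dimethoxyphenyl)-1-hydroxypropan-2-yl]-4-fluoro-5-methoxybenzaldehyde
Product: 14 (2S,3S)-2-(3,4-dimethoxyphenyl)-7-methoxy-3-methyl-2,3-dihydro-1-benzofuran-5-carbaldehyde, via sodium alkoxide 13 (not isolated)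
Conditions: NaH, THF/DMF, 0 °C → rt
Reagents that add atoms: none
Why: NaH turns the secondary alcohol into alkoxide 13, whose oxygen adds to the fluorine-bearing C7a to give a Meisenheimer anion delocalised onto C5 and into the formyl group, and loss of fluoride then restores the aromatic ring (addition–elimination). The closest known reaction type is the intramolecular nucleophilic aromatic substitution of aryl fluorides activated by a para carbonyl group to give 2,3-dihydrobenzofurans. Ring B closes in the 5-exo-trig mode through the new O1–C7a bond, with C2, C3 and C3a already in place. No new stereocentre arises and no bond to C2 or C3 is broken, so the (1S,2S) alcohol maps onto the (2S,3S) trans ring. The step needs only site selectivity and chemoselectivity: the single fluorine fixes the site, its para relation to the formyl group supplies the activation, and alkoxide addition to the aldehyde is reversible whereas fluoride loss is not.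

**Step 9**
Reactants: 14 (2S,3S)-2-(3,4-dimethoxyphenyl)-7-methoxy-3-methyl-2,3-dihydro-1-benzofuran-5-carbaldehyde; 15 triethyl phosphonoacetate
Product: 16 ethyl (E)-3-[(2S,3S)-2-(3,4-dimethoxyphenyl)-7-methoxy-3-methyl-2,3-dihydro-1-benzofuran-5-yl]prop-2-enoate
Conditions: LiCl, DBU, MeCN, rt
Reagents that add atoms: none
Why: Horner–Wadsworth–Emmons olefination under Masamune–Roush conditions gives the (E)-enoate from an aryl aldehyde, and the mild amine base cannot epimerise the non-acidic C2 and C3 centres.

**Step 10**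
Reactants: 16 ethyl (E)-3-[(2S,3S)-2-(3,4-dimethoxyphenyl)-7-methoxy-3-methyl-2,3-dihydro-1-benzofuran-5-yl]prop-2-enoate
Product: 17 (E)-3-[(2S,3S)-2-(3,4-dimethoxyphenyl)-7-methoxy-3-methyl-2,3-dihydro-1-benzofuran-5-yl]prop-2-en-1-ol
Conditions: i-Bu2AlH, CH2Cl2, −78 °C; aq. potassium sodium tartrate work-up
Reagents that add atoms: none
Why: 1,2-Reduction of an α,β-unsaturated ester by diisobutylaluminium hydride at low temperature gives the allylic alcohol without touching the alkene, and the non-acidic work-up protects the benzylic C2–O bond.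

**Compound list**
1 | 4-fluoro-3-methoxybenzaldehyde | COc1cc(C=O)ccc1F | starting material
2 | 4-(dimethoxymethyl)-1-fluoro-2-methoxybenzene | COc1cc(C(OC)OC)ccc1F | intermediate
3 | [5-(dimethoxymethyl)-2-fluoro-3-methoxyphenyl]lithium | COc1cc(C(OC)OC)cc([Li])c1F | intermediate
4 | 5-(dimethoxymethyl)-2-fluoro-1-iodo-3-methoxybenzene | COc1cc(C(OC)OC)cc(I)c1F | intermediate
5 | 4-iodo-1,2-dimethoxybenzene | COc1ccc(I)cc1OC | starting material
6 | propyne | CC#C | starting material
7 | 1,2-dimethoxy-4-(prop-1-yn-1-yl)benzene | CC#Cc1ccc(OC)c(OC)c1 | intermediate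
8 | 2-[(Z)-1-(3,4-dimethoxyphenyl)prop-1-en-2-yl]-4,4,5,5-tetramethyl-1,3,2-dioxaborolane | COc1ccc(/C=C(\C)B2OC(C)(C)C(C)(C)O2)cc1OC | intermediate
9 | 5-(dimethoxymethyl)-1-[(E)-1-(3,4-dimethoxyphenyl)prop-1-en-2-yl]-2-fluoro-3-methoxybenzene | COc1ccc(/C=C(\C)c2cc(C(OC)OC)cc(OC)c2F)cc1OC | intermediate
10 | [(1S,2R)-2-[5-(dimethoxymethyl)-2-fluoro-3-methoxyphenyl]-1-(3,4-dimethoxyphenyl)propyl](isopinocampheyl)borane, isopinocampheyl group from (−)-α-pinene | COc1ccc([C@@H](B[C@H]2C[C@H]3C[C@@H]([C@@H]2C)C3(C)C)[C@@H](C)c4cc(C(OC)OC)cc(OC)c4F)cc1OC | intermediate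
11 | (1S,2S)-2-[5-(dimethoxymethyl)-2-fluoro-3-methoxyphenyl]-1-(3,4-dimethoxyphenyl)propan-1-ol | COc1ccc([C@@H](O)[C@@H](C)c2cc(C(OC)OC)cc(OC)c2F)cc1OC | intermediate
12 | 3-[(1S,2S)-1-(3,4-dimethoxyphenyl)-1-hydroxypropan-2-yl]-4-fluoro-5-methoxybenzaldehyde | COc1ccc([C@@H](O)[C@@H](C)c2cc(C=O)cc(OC)c2F)cc1OC | intermediate
13 | sodium (1S,2S)-1-(3,4-dimethoxyphenyl)-2-(2-fluoro-5-formyl-3-methoxyphenyl)propan-1-olate | COc1ccc([C@@H]([O-])[C@@H](C)c2cc(C=O)cc(OC)c2F)cc1OC.[Na+] | intermediate
14 | (2S,3S)-2-(3,4-dimethoxyphenyl)-7-methoxy-3-methyl-2,3-dihydro-1-benzofuran-5-carbaldehyde | COc1ccc([C@H]2Oc3c(OC)cc(C=O)cc3[C@@H]2C)cc1OC | intermediate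
15 | triethyl phosphonoacetate | CCOC(=O)CP(=O)(OCC)OCC | starting material
16 | ethyl (E)-3-[(2S,3S)-2-(3,4-dimethoxyphenyl)-7-methoxy-3-methyl-2,3-dihydro-1-benzofuran-5-yl]prop-2-enoate | COc1ccc([C@H]2Oc3c(OC)cc(/C=C/C(=O)OCC)cc3[C@@H]2C)cc1OC | intermediate
17 | (E)-3-[(2S,3S)-2-(3,4-dimethoxyphenyl)-7-methoxy-3-methyl-2,3-dihydro-1-benzofuran-5-yl]prop-2-en-1-ol | COc1ccc([C@H]2Oc3c(OC)cc(/C=C/CO)cc3[C@@H]2C)cc1OC | target

**Count**
Total steps: 10. Longest linear sequence: 8 steps (1, 2, 5, 6, 7, 8, 9, 10); steps 3 and 4 form the two-step side branch to boronate 8.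

**Steps most likely to fail**

Step 2. Site control in the deprotonation may be lost, with metalation between the methoxy and acetal groups instead of next to fluorine, or the ortho-fluoro aryllithium may lose LiF before it is trapped. Fallback: setting out from 2, an iridium-catalysed C–H borylation ([Ir(OMe)(cod)]2, 4,4′-di-tert-butyl-2,2′-bipyridine, B2pin2, THF, 80 °C) is governed by sterics and by the activating effect of an ortho fluorine. It should functionalise only the C–H next to fluorine and give 2-[5-(dimethoxymethyl)-2-fluoro-3-methoxyphenyl]-4,4,5,5-tetramethyl-1,3,2-dioxaborolane F1. Copper-mediated iododeboronation (CuI, 1,10-phenanthroline, KI, MeOH/H2O, air, 80 °C) then comes back to the route at 4.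

Step 6. Facial discrimination by the chiral borane may be poor, or addition to the hindered diaryl alkene may be sluggish, which would erode the enantiomeric purity of both centres at once. Fallback: setting out from 9, hydroboration with BH3·SMe2 and NaOH/H2O2 still adds syn and should give the racemic like alcohol rac-(1S*,2S*)-2-[5-(dimethoxymethyl)-2-fluoro-3-methoxyphenyl]-1-(3,4-dimethoxyphenyl)propan-1-ol F2. Esterification with (S)-2-methoxy-2-phenylacetic acid (DCC, DMAP, CH2Cl2) would give two diastereomeric esters to be separated by chromatography or crystallisation: the (1S,2S)-propyl (S)-2-methoxy-2-phenylacetate F3 and the (1R,2R)-propyl (S)-2-methoxy-2-phenylacetate F4. Saponification of F3 (LiOH, THF/H2O) comes back to the route at 11; F4 is discarded.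

Step 8. The alkoxide may be captured reversibly by the formyl group, or hydride may be transferred from the alkoxide carbon to an aldehyde; either removes the activation before fluoride is displaced, and shielding of C7a by the flanking methoxy group would slow the wanted attack further. Fallback: setting out from 12, the formyl group is converted into a cyano group (I2, aqueous NH3, THF, rt) to give 3-[(1S,2S)-1-(3,4-dimethoxyphenyl)-1-hydroxypropan-2-yl]-4-fluoro-5-methoxybenzonitrile F5. The para nitrile activates the C–F bond equally well but is neither an alkoxide trap nor a hydride acceptor. The same ring closure (NaH, THF/DMF) would give (2S,3S)-2-(3,4-dimethoxyphenyl)-7-methoxy-3-methyl-2,3-dihydro-1-benzofuran-5-carbonitrile F6. Reduction with i-Bu2AlH (toluene, −78 °C) and mild hydrolysis of the imine comes back to the route at 14.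

**Further compounds**
F1 | step 2 | 2-[5-(dimethoxymethyl)-2-fluoro-3-methoxyphenyl]-4,4,5,5-tetramethyl-1,3,2-dioxaborolane | COc1cc(C(OC)OC)cc(B2OC(C)(C)C(C)(C)O2)c1F
F2 | step 6 | rac-(1S*,2S*)-2-[5-(dimethoxymethyl)-2-fluoro-3-methoxyphenyl]-1-(3,4-dimethoxyphenyl)propan-1-ol | COc1ccc([C@@H](O)[C@@H](C)c2cc(C(OC)OC)cc(OC)c2F)cc1OC.COc1ccc([C@H](O)[C@H](C)c2cc(C(OC)OC)cc(OC)c2F)cc1OC
F3 | step 6 | (1S,2S)-2-[5-(dimethoxymethyl)-2-fluoro-3-methoxyphenyl]-1-(3,4-dimethoxyphenyl)propyl (S)-2-methoxy-2-phenylacetate | COc1ccc([C@@H](OC(=O)[C@@H](OC)c2ccccc2)[C@@H](C)c3cc(C(OC)OC)cc(OC)c3F)cc1OC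
F4 | step 6 | (1R,2R)-2-[5-(dimethoxymethyl)-2-fluoro-3-methoxyphenyl]-1-(3,4-dimethoxyphenyl)propyl (S)-2-methoxy-2-phenylacetate | COc1ccc([C@H](OC(=O)[C@@H](OC)c2ccccc2)[C@H](C)c3cc(C(OC)OC)cc(OC)c3F)cc1OC
F5 | step 8 | 3-[(1S,2S)-1-(3,4-dimethoxyphenyl)-1-hydroxypropan-2-yl]-4-fluoro-5-methoxybenzonitrile | COc1ccc([C@@H](O)[C@@H](C)c2cc(C#N)cc(OC)c2F)cc1OC
F6 | step 8 | (2S,3S)-2-(3,4-dimethoxyphenyl)-7-methoxy-3-methyl-2,3-dihydro-1-benzofuran-5-carbonitrile | COc1ccc([C@H]2Oc3c(OC)cc(C#N)cc3[C@@H]2C)cc1OC
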